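Start from the loss.

| flask | starting material | partner | time |
|---|---|---|---|
| gamma | 0.400 M | 0.320 M |  |
| delta | 0.160 M | 0.0800 M |  |
| alpha | 0.400 M | 0.640 M |  |
| theta | 1.20 M | 0.320 M |  |
| eta | 1.20 M | 0.110 M | 150 s |

- gamma run (time / s: [starting material] / M): 11: 0.3485; 35: 0.2734; 66: 0.2171; 100: 0.1817; 150: 0.1496
- delta run (time / s: [starting material] / M): 11: 0.1537; 35: 0.1393; 66: 0.1250; 100: 0.1127; 150: 0.1002
- alpha run (time / s: [starting material] / M): 11: 0.3214; 35: 0.2247; 66: 0.1590; 100: 0.1256; 150: 0.0993
- theta run (time / s: [starting material] / M): 11: 0.9627; 35: 0.6807; 66: 0.5054; 100: 0.4019; 150: 0.3154

(scatter of a reading: 0.001 M)

- the power of [partner] that the first rate follows, about the charge of the gamma run; measure it at two percent of starting material made into product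
- the power of [starting material] that the first rate follows, about the charge of the gamma run; measure it at two percent of starting material made into product (one fixed amount of product, the same in the runs compared)
- starting material in the eta run at 150 s, as a share of the starting material charged

- Overall: starting material + partner -> product.
- Constant volume, constant temperature.
- "The second partner" is partner.
- An order is taken over about fifteen percent of the charge, up and down.

By 150 s, theta has lost 0.885 M of starting material, more than its 0.320 M of partner, so some loss runs without partner. My scale has a plain zero: if each starting material left with one partner, doubling the partner would double the early loss, and if none did, the loss would stay as it was. Alpha carries twice gamma's partner on the same starting material, and at 11 s gamma has lost 0.0515 M and alpha 0.0786 M. Their ratio less one reads 52.6%. This is the partner share, the part of gamma's loss of starting material over the first 11 s that goes with partner, a selectivity averaged over that interval and read from scattered readings, not an instantaneous value.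

I take the partner route as first order in each reactant, so I commit to 1 for both orders, and I take the rest as one power of c(starting material) steeper. Gamma's rest stands at 0.900 of its partner route. Theta has 3.00 times gamma's starting material on the same partner, so its share falls to 27.0%. Theta's reciprocal of c(starting material) gains 2.34 L mol⁻¹ by 150 s. Eta starts from the same starting material, so, assuming that share holds through the run, I keep the rest of this gain and scale the partner part by 0.344. Eta then gains 1.92 L mol⁻¹, which leaves 30.2% of its charge.

The weak link is the first difference, so I push each loss one scatter apart: the share becomes 57.6% and eta 31.0%.

The forecast differs from my reckoning: partner order 0.7, starting-material order 1.4, and eta at 40%, higher than mine. Of the second order it says “lower than the within-run order, which suggests inhibition or saturation”.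

The flask gives partner order 1.1, starting-material order 1.0, and eta at 28.7%.

    starting material + partner ⇌ product (0.02450 L mol⁻¹ s⁻¹, 0.004150 s⁻¹)
    2 starting material → homo dimer (0.006140 L mol⁻¹ s⁻¹)
    starting material → decomposed substrate (4.090 × 10⁻⁴ s⁻¹)

Alpha's product formation runs at 2.1 times gamma's, where two percent of gamma's starting material has turned, against a loss ratio of 1.53. The partner share of gamma's mean loss rate over the first 11 s is 0.00246 M s⁻¹, against 0.0029 M s⁻¹ of product formation where two percent of gamma's starting material has turned. Delta's charge puts the share at 41.0%, so its mean loss rate over the first 11 s yields 2.35 × 10⁻⁴ M s⁻¹, against 2.2 × 10⁻⁴ M s⁻¹ of product formation at that same amount turned.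

All runs are calculated on assumed constants, and the scatter is random.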